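**Retrosynthetic overview**
- The target is the all-cis oxolane (H-2, H-3 and H-4 on one face). C3 and C4 are therefore set last, by syn hydrogenation of the C3=C4 bond of a 2-aryl-2,5-dihydrofuran from the face anti to the C2 aryl group.
- Key disconnection: the C4–CH2Ar bond together with the O1–C5 bond. C4 lies between the ring CH2 (C5, bonded to O1) and C3 (which carries C2–OH and the C1 carbon), so C3=C4=C5 can be an allene whose central carbon takes the benzyl group while the C2 hydroxyl closes the oxolane 5-endo.
- The α-hydroxy allenoate comes from a propargylic carbonate by Pd/CO (C3–C1 bond). Its carbinol centre (C2, the only stereocentre carried) comes from catalytic asymmetric alkynylation of 3,4,5-trimethoxybenzaldehyde (C2–C3 bond).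
- Ring order: both benzene rings are bought; the oxolane is the only ring made, in the key step.

Key step: step 4

Assumption: 2 and 6 are taken as purchasable (6 is otherwise one NaBH4 reduction away from 2,4,5-trimethoxybenzaldehyde), and the ligand antipode in step 1 is chosen to give the (S)-carbinol.

**Route**

Step 1
Reactants: 1 3,4,5-trimethoxybenzaldehyde; 2 methyl prop-2-yn-1-yl carbonate
Product: 4 (S)-4-hydroxy-4-(3,4,5-trimethoxyphenyl)but-2-yn-1-yl methyl carbonate, via methylzinc alkynylide 3 (not isolated)
Conditions: Me2Zn (3 equiv), ProPhenol ligand (10 mol %), Ph3PO (20 mol %), toluene, 0–4 °C; aq NH4Cl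
Reagents that add atoms: none
Why: Catalytic asymmetric alkynylation of an aldehyde, in which dimethylzinc converts 2 into alkynylzinc 3 and this adds to one carbonyl face inside the chiral dinuclear zinc–ProPhenol pocket, so the (S)-carbinol centre (the future C2) is set by the ligand while the carbonate is inert to alkynylzinc species.

Step 2
Reactants: 4 (S)-4-hydroxy-4-(3,4,5-trimethoxyphenyl)but-2-yn-1-yl methyl carbonate
Product: 5 methyl (S)-2-[hydroxy(3,4,5-trimethoxyphenyl)methyl]buta-2,3-dienoate
Conditions: Pd(OAc)2 (5 mol %), PPh3 (10 mol %), CO (1–5 atm), MeOH, rt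
Reagents that add atoms: carbon monoxide, [C-]#[O+]; methanol, CO
Why: Palladium-catalysed SN2′ alkoxycarbonylation of a primary propargylic carbonate, in which ionisation at C5 and CO capture at C3 install the C1 ester and turn C3–C4–C5 into the terminal 1,2-diene under neutral, base-free conditions that leave the carbinol centre untouched.

Step 3
Reactants: 6 2,4,5-trimethoxybenzyl alcohol
Product: 7 methyl 2,4,5-trimethoxybenzyl carbonate
Conditions: ClCO2Me, pyridine, CH2Cl2, 0 °C
Reagents that add atoms: methyl chloroformate, COC(=O)Cl
Why: O-acylation of the primary benzylic alcohol with a chloroformate should give a storable, halide-free benzyl donor that Pd(0) can ionise.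

Step 4
Reactants: 5 methyl (S)-2-[hydroxy(3,4,5-trimethoxyphenyl)methyl]buta-2,3-dienoate; 7 methyl 2,4,5-trimethoxybenzyl carbonate
Product: 10 methyl (S)-4-(2,4,5-trimethoxybenzyl)-2-(3,4,5-trimethoxyphenyl)-2,5-dihydrofuran-3-carboxylate, via benzylpalladium(II) methoxide 8 (not isolated), via C4-palladated dihydrofuran 9 (not isolated)
Conditions: Pd2(dba)3 (2.5 mol %), DPEphos (6 mol %), THF, 50–60 °C
Reagents that add atoms: none
Why: Proposed new method: Pd(0) ionises benzylic carbonate 7 with loss of CO2 to the electrophilic benzylpalladium(II) methoxide 8, which binds the distal C4=C5 π-bond of allene 5; the C2 hydroxyl (its proton leaving as methanol) adds anti to palladium at the terminal carbon C5 to give σ-vinyl species 9, and reductive elimination forms the C4–CH2Ar bond and returns Pd(0). The closest known reaction type is the Pd-catalysed coupling–cyclisation of 2,3-allenols and 2,3-allenoic acids with allyl, aryl and alkenyl halides (giving 4-substituted 2,5-dihydrofurans and β-substituted butenolides), combined with the known ionisation of benzylic carbonates to η3-benzylpalladium species; a benzylic carbonate has not been used in this manifold. The oxolane ring is closed through the O1–C5 bond by 5-endo attack on the terminal allene carbon (C3 and C4 stay in the ring); if benzyl migration to the central carbon comes first, the resulting C3–C4–C5 π-allyl is closed by the same oxygen at C5 and gives the same product. No new stereocentre is formed: C2 is not a reacting centre and is carried through unchanged, to serve as the sole control element in step 6. The step needs carbon on the central and oxygen on the terminal allene carbon rather than O-benzylation or oxirane closure at C3; this is secured by the fully substituted, ester-bearing C3 (no attack there, and conjugation leaves C4=C5 as the electron-rich π-bond for Pd), by C1 being held as an ester so that the C2 hydroxyl is the only nucleophile, and by base-free conditions that suppress retro-aldol loss of the carbinol centre.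

Step 5
Reactants: 10 methyl (S)-4-(2,4,5-trimethoxybenzyl)-2-(3,4,5-trimethoxyphenyl)-2,5-dihydrofuran-3-carboxylate
Product: 11 [(S)-4-(2,4,5-trimethoxybenzyl)-2-(3,4,5-trimethoxyphenyl)-2,5-dihydrofuran-3-yl]methanol
Conditions: DIBAL-H (2.5 equiv), CH2Cl2, −78 °C; Rochelle salt
Reagents that add atoms: none
Why: DIBAL-H 1,2-reduction of the conjugated ester to the allylic alcohol at low temperature should touch neither the alkene nor the C2 centre and unveils the hydroxyl that binds iridium in the last step.

Step 6
Reactants: 11 [(S)-4-(2,4,5-trimethoxybenzyl)-2-(3,4,5-trimethoxyphenyl)-2,5-dihydrofuran-3-yl]methanol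
Product: 12 [(2R,3R,4R)-4-(2,4,5-trimethoxybenzyl)-2-(3,4,5-trimethoxyphenyl)oxolan-3-yl]methanol
Conditions: H2 (1–10 atm), [Ir(cod)(PCy3)(py)]PF6 (5 mol %), CH2Cl2, rt
Reagents that add atoms: none
Why: Hydroxyl-directed homogeneous hydrogenation of a tetrasubstituted allylic alcohol, in which iridium bound to the C3 hydroxymethyl group delivers both hydrogens syn to the flat dihydrofuran from the face anti to the C2 aryl group, so syn addition fixes the 3,4-cis relation and the C2 centre fixes 2,3-cis, giving the all-cis (2R,3R,4R) oxolane without a hydrogenolytic metal surface near the benzylic C2–O bond.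

**Compound list**

1 | 3,4,5-trimethoxybenzaldehyde | COc1cc(C=O)cc(OC)c1OC | starting material
2 | methyl prop-2-yn-1-yl carbonate | COC(=O)OCC#C | starting material
3 | methylzinc alkynylide of 2 | COC(=O)OCC#C[Zn]C | intermediate (not isolated)
4 | (S)-4-hydroxy-4-(3,4,5-trimethoxyphenyl)but-2-yn-1-yl methyl carbonate | COC(=O)OCC#C[C@@H](O)c1cc(OC)c(OC)c(OC)c1 | intermediate
5 | methyl (S)-2-[hydroxy(3,4,5-trimethoxyphenyl)methyl]buta-2,3-dienoate | COC(=O)C(=C=C)[C@@H](O)c1cc(OC)c(OC)c(OC)c1 | intermediate
6 | 2,4,5-trimethoxybenzyl alcohol | COc1cc(OC)c(OC)cc1CO | starting material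
7 | methyl 2,4,5-trimethoxybenzyl carbonate | COC(=O)OCc1cc(OC)c(OC)cc1OC | intermediate
8 | (2,4,5-trimethoxybenzyl)palladium(II) methoxide, phosphine ligands omitted | CO[Pd]Cc1cc(OC)c(OC)cc1OC | intermediate (not isolated)
9 | methyl (S)-4-[(2,4,5-trimethoxybenzyl)palladio]-2-(3,4,5-trimethoxyphenyl)-2,5-dihydrofuran-3-carboxylate, phosphine ligands omitted | COC(=O)C1=C([Pd]Cc2cc(OC)c(OC)cc2OC)CO[C@H]1c3cc(OC)c(OC)c(OC)c3 | intermediate (not isolated)
10 | methyl (S)-4-(2,4,5-trimethoxybenzyl)-2-(3,4,5-trimethoxyphenyl)-2,5-dihydrofuran-3-carboxylate | COC(=O)C1=C(Cc2cc(OC)c(OC)cc2OC)CO[C@H]1c3cc(OC)c(OC)c(OC)c3 | intermediate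
11 | [(S)-4-(2,4,5-trimethoxybenzyl)-2-(3,4,5-trimethoxyphenyl)-2,5-dihydrofuran-3-yl]methanol | OCC1=C(Cc2cc(OC)c(OC)cc2OC)CO[C@H]1c3cc(OC)c(OC)c(OC)c3 | intermediate
12 | [(2R,3R,4R)-4-(2,4,5-trimethoxybenzyl)-2-(3,4,5-trimethoxyphenyl)oxolan-3-yl]methanol (all-cis) | COc1cc(OC)c(OC)cc1C[C@H]1CO[C@@H](c2cc(OC)c(OC)c(OC)c2)[C@H]1CO | target

**Step count and risks**

Total step count: 6. Longest linear sequence: 5 (steps 1, 2, 4, 5, 6).

Steps most likely to fail:

1. Step 4 (Proposed new method). What may go wrong: O-benzylation of the carbinol by the η3-benzylpalladium cation, closure at C3 to a vinyl oxirane, protodepalladation to the unbenzylated dihydrofuran, or retro-aldol erosion of the ee. The fallback uses known chemistry, sets out from 5 and 6 and comes back at 10. 5-Endo iodoetherification of the α-allenol 5 (I2, NaHCO3, MeCN, 0 °C) should give methyl (S)-4-iodo-2-(3,4,5-trimethoxyphenyl)-2,5-dihydrofuran-3-carboxylate F1, the hydroxyl being a better nucleophile than the ester carbonyl. Alcohol 6 is converted with SOCl2 (CH2Cl2, 0 °C) into 2,4,5-trimethoxybenzyl chloride F2, and zinc insertion (Zn dust, LiCl, THF) gives (2,4,5-trimethoxybenzyl)zinc chloride F3. Negishi coupling of F1 with F3 (Pd(OAc)2, SPhos, THF, rt) forms the same C4–CH2 bond and returns to 10.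

2. Step 6. What may go wrong: insufficient facial discrimination on the flat ring, migration of the double bond to the enol ether before reduction, or ionisation of the allylic and benzylic C2–O bond by the acidic cationic iridium hydride. The fallback sets out from 10 and comes back at 12. Heterogeneous hydrogenation at the ester stage (H2, Rh/Al2O3, EtOAc), where the surface approaches anti to the aryl group without a directing group, should give methyl (2R,3S,4R)-4-(2,4,5-trimethoxybenzyl)-2-(3,4,5-trimethoxyphenyl)oxolane-3-carboxylate F4. This is reduced at once with LiAlH4 (THF, 0 °C), before C3 can epimerise, to give 12.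

3. Step 2. What may go wrong: capture of the propargyl/allenyl-palladium species by the neighbouring hydroxyl or by CO2 (cyclic carbonate), phosphine- or methoxide-induced cycloisomerisation of the hydroxy allenoate, or double carbonylation. The fallback sets out from 4 and comes back at 5. The carbinol is silylated (TBSCl, imidazole, DMF) to (S)-4-[(tert-butyldimethylsilyl)oxy]-4-(3,4,5-trimethoxyphenyl)but-2-yn-1-yl methyl carbonate F5. Carbonylation as in step 2 should give methyl (S)-2-{[(tert-butyldimethylsilyl)oxy](3,4,5-trimethoxyphenyl)methyl}buta-2,3-dienoate F6, and desilylation with HF·pyridine (THF, 0 °C) returns to 5.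

**Further compounds**

F1 | step 4 | methyl (S)-4-iodo-2-(3,4,5-trimethoxyphenyl)-2,5-dihydrofuran-3-carboxylate | COC(=O)C1=C(I)CO[C@H]1c3cc(OC)c(OC)c(OC)c3
F2 | step 4 | 2,4,5-trimethoxybenzyl chloride | COc1cc(OC)c(OC)cc1CCl
F3 | step 4 | (2,4,5-trimethoxybenzyl)zinc chloride | COc1cc(OC)c(OC)cc1C[Zn]Cl
F4 | step 6 | methyl (2R,3S,4R)-4-(2,4,5-trimethoxybenzyl)-2-(3,4,5-trimethoxyphenyl)oxolane-3-carboxylate | COc1cc(OC)c(OC)cc1C[C@H]1CO[C@@H](c2cc(OC)c(OC)c(OC)c2)[C@H]1C(=O)OC
F5 | step 2 | (S)-4-[(tert-butyldimethylsilyl)oxy]-4-(3,4,5-trimethoxyphenyl)but-2-yn-1-yl methyl carbonate | COC(=O)OCC#C[C@@H](O[Si](C)(C)C(C)(C)C)c1cc(OC)c(OC)c(OC)c1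
F6 | step 2 | methyl (S)-2-{[(tert-butyldimethylsilyl)oxy](3,4,5-trimethoxyphenyl)methyl}buta-2,3-dienoate | COC(=O)C(=C=C)[C@@H](O[Si](C)(C)C(C)(C)C)c1cc(OC)c(OC)c(OC)c1
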